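All runs stem from a simulated flask on assumed constants; scatter was added.

Time first: how long does a closed flask go on making target, and how long does it then stand?

in all of them: starting material 23 mM; free catalyst 0.053 mol%

|  | partner | protic impurity | remark | time |
|---|---|---|---|---|
| birch | 0.80 equiv | 1.15 mM | run made earlier |  |
| elm | 0.80 equiv | 1.6 mM | run made earlier |  |
| cedar | 0.80 equiv | 2.5 mM | run made earlier |  |
| alder | 1.6 equiv | 1.15 mM | run made earlier |  |
| grey | 0.800 equiv | 1.15 mM | plug flow through a tube for 5.0 h, no back-mixing | 5.0 h |
| amber | 0.800 equiv | 1.15 mM | one stirred flow tank at steady state, fed with the mixture as stated, mean residence time 5.0 h |  |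
| green | 0.800 equiv (fed, over 4.00 h) | 1.15 mM | all but partner at the start; partner goes in evenly over 4.00 h, the run ends at 5.0 h | 5.0 h |
| teal | 0.800 equiv | 1.15 mM | a closed flask charged with all of it at once and left for 5.0 h | 5.0 h |

| run | time / h | target / % | isomer of the product / % |
|---|---|---|---|
| birch | 0.667 | 15.5 | 2.9 |
| birch | 1.33 | 26.2 | 14.9 |
| birch | 2.00 | 32.0 | 29.4 |
| birch | 2.50 | 34.1 | 40.1 |
| birch | 3.00 | 28.1 | 51.1 |
| elm | 0.667 | 16.2 | 2.6 |
| elm | 1.33 | 24.1 | 17.4 |
| elm | 2.00 | 32.7 | 29.6 |
| elm | 2.50 | 32.1 | 41.2 |
| elm | 3.00 | 29.8 | 51.2 |
| cedar | 0.250 | 5.8 | 1.2 |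
| cedar | 0.833 | 18.3 | 7.2 |
| cedar | 1.33 | 25.5 | 16.6 |
| cedar | 2.00 | 29.5 | 29.8 |
| cedar | 3.00 | 29.0 | 53.0 |
| alder | 0.250 | 6.0 | 1.8 |
| alder | 0.833 | 18.1 | 5.8 |
| alder | 1.33 | 26.1 | 18.3 |
| alder | 2.00 | 30.6 | 30.9 |
| alder | 3.00 | 36.4 | 53.0 |

(standard deviation of a reading: 1 percentage point)

- the set-up with the highest share of target in all that became target or isomer of the product, at the outlet or at the end ("none" if the first two lie within 2 percentage points) (grey / amber / green / teal / none)
- share of target in all that became target or isomer of the product, at the outlet or at the end, grey
- share of target in all that became target or isomer of the product, at the outlet or at the end, amber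
- share of target in all that became target or isomer of the product, at the outlet or at the end, green
- share of target in all that became target or isomer of the product, at the outlet or at the end, teal

- the stated concentrations are those of everything mixed, before any reaction; amounts are the same in each set-up
- what was read earlier has a scatter of 1 percentage point, one standard deviation
- the feed brings no volume worth counting
- the earlier runs were made in a closed, stirred flask

I read the birch run as one curve. Target and isomer of the product together climbed straight from the start, with a slope of 0.297 h⁻¹ in fractions of the charge. Alder, with twice the partner, held 0.298 h⁻¹ up to 3.00 h, so the making looked zero order in partner. Partner is the limiting reagent in teal, and its charge divided by that slope gives the run-out time, 2.70 h.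

In birch, isomer lagged at first and crossed target between 2.00 h and 2.50 h. Its later slope, 0.217 h⁻¹, was smaller than the making, so target still climbed, to a highest reading of 34.1%. Per unit of target that drain is 0.636 h⁻¹. Teal then stands 2.30 h past run-out, and the readings end before any level shows. Grey, plug flow, follows the same clock. Running that drain down from the peak, I reckoned a share near 9.83% for teal.

The forecast gave 4% for grey, 13% for amber, 6% for green and 4% for teal, with amber best; its target “then is nearly gone by 5 h”. For teal that stands below my own figure.

The simulation gave 16.7% for grey, 28.2% for amber, 22.1% for green and 16.7% for teal, with amber best. The choice held, but teal stood 13 percentage points above the forecast.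

    starting material + free catalyst → catalyst intermediate A (k = 250 M⁻¹ s⁻¹)
    catalyst intermediate A → catalyst intermediate B (k = 0.910 s⁻¹)
    partner + catalyst intermediate B → catalyst intermediate C (k = 1100 M⁻¹ s⁻¹)
    catalyst intermediate C → free catalyst + target (k = 0.210 s⁻¹)
    starting material + protic impurity → quenched substrate (k = 0.150 M⁻¹ s⁻¹)
    starting material → decomposition product (k = 9.10 × 10⁻⁷ s⁻¹)
    target ⇌ isomer of the product (K = 6.20, k = 2.40 × 10⁻⁴ s⁻¹)

With partner at 0% in teal at the end, the free time I had reckoned, 2.30 h, is longer than the relaxation half-life of target and isomer, 0.691 h, about 3.33 of them. So teal ended near balance, not empty: its share at 50.0 h is 13.9%. Target survives through the backward run from isomer; without it teal gives 5.12%, not 16.7%.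

In a neighbour flask, teal with 0.021 mol% of free catalyst, a slope taken in proportion to catalyst is 0.118 h⁻¹, so I reckoned run-out at 6.80 h, later than 5.0 h, and 26.5% of the partner still there at the end. The flask kept 24% of its partner and a share of 30.5%.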